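Points of E gained per point of J consumed: in that unit I decide whether the next run keeps the short interval between the portions of J or moves to a longer one.

| flask | J | X | remark | time |
|---|---|---|---|---|
| west | 0.0050 M (in portions, 4) | 1.5 equiv | run made earlier; portions every 2.5 h |  |
| south-east | 0.0075 M (in portions, 4) | 1.5 equiv | run made earlier; portions every 2.5 h |  |
| red | 0.010 M (in portions, 4) | 1.50 equiv | the portions of J follow each other after 2.5 h, the first at the start | 2.5 d |
| blue | 0.010 M (in portions, 4) | 1.50 equiv | the portions of J follow each other after 5.0 h, the first at the start | 2.5 d |
| grey | 0.010 M (in portions, 4) | 1.50 equiv | the portions of J follow each other after 10 h, the first at the start | 2.5 d |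

| run | time / d | E / % | J / % |
|---|---|---|---|
| west | 0.250 | 11.8 | 62.5 |
| west | 0.500 | 26.6 | 69.5 |
| west | 1.25 | 39.1 | 45.5 |
| west | 3.00 | 34.2 | 30.8 |
| south-east | 0.250 | 15.7 | 57.6 |
| south-east | 0.500 | 34.6 | 61.4 |
| south-east | 1.25 | 48.6 | 38.1 |
| south-east | 3.00 | 45.4 | 27.8 |

(each reading ± 0.3 percentage points)

- a reading or a percentage of E counts all its forms, free or not
- "hardly changes" means that all values lie within two and a half points (for a concentration: within two and a half percent of the largest)

* amount of E at the end, in percent of the J charged for red, blue, grey, in this order
* the course of these numbers from the first flask to the last (rises all the way / falls all the way / rises, then falls / falls, then rises / hardly changes)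

J and E together fall short of the charge, so counting J consumed does not count E made. Between 0.500 d and 1.25 d, after its last portion, the south-east run reads 0.601 as the rise of E over the fall of J, which I call the return on J, a net ratio of two changes, read for that window of time. The west run reads 0.521 over the same window. From 1.25 d to 3.00 d the returns are −0.311 in the south-east run and −0.333 in the west run, since J still falls and E now falls with it.

The decision hangs on what this return follows. The grey flask charges its last portion at 1.25 d, half of its time and just where the earlier runs stop paying. If the return follows the age of the flask, that portion costs E. If it follows fresh J, the portion pays as an early one does. I take the second reading, so I expect a flat row and keep the interval at 2.5 h, with no number of my own for the row.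

The forecast gives 53%, 53.3% and 54%, so hardly changes, on the ground that by the end “the system is near quasi-equilibrium”.

The flasks give 54.7%, 54.3% and 52.8%, crystals Q counted in E: hardly changes.

    J + X → G + E (k = 0.00220 L mol⁻¹ s⁻¹)
    X + G ⇌ Z, settled at all times (K = 1.80 × 10⁵ L mol⁻¹)
    Q ⇌ E, rate k3*(cs3 - [E]) while solid is left; crystals form when [E] > cs3 (solubility = 2.00 mM, k = 0.00220 s⁻¹)
    E ⇌ D (K = 1.50, k = 6.90 × 10⁻⁶ s⁻¹)

In the red flask the step between dissolved E and D has a relaxation half-life of 0.698 d by itself, short against the 2.5 d of the run. Red returns −0.0537 from 1.25 d to 2.50 d, less than the 0.601 read earlier. Grey, with its last portion counted as J to be consumed, returns 0.612 over the same stretch, close to 0.601, and ends with E at 52.8%.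

The data were computed from invented constants; noise was put on by code.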